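## Retrosynthetic overview

1. Ring D is closed last by an intramolecular Claisen acylation (C8–C15) of a tricyclic lactone ester, with C16 set by protonation of the resulting enolate; desilylation of O-11 then gives the target.
2. The C15–C17 unit is added to C13 by a Mukaiyama–Michael reaction on a C11 enone, which comes from the C11=C12 alkene of the key cycloadduct.
3. Key step: an intramolecular Diels–Alder reaction of a C20 acrylate onto a C9 butadienyl group forms the δ-lactone (ring B) and ring C together.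
4. Ring A and its γ-lactone come from a Diels–Alder reaction of 4-vinylbutenolide with a glycerol-acetal-bearing α-substituted acrolein (sets C10), followed by cuprate methylation (C4, C5).
5. Ring order: A → B/C → D. All chirality is relayed from (S)-butane-1,2,4-triol acetonide (from (S)-malic acid).

Assumption: atom labels C1–C20 are the ent-kaurane positions of the target; β is the face of H-5, H-9 and the C15–C16 bridge, α the face of C19, C20 and O-11 (target = 4R,5R,8S,9S,10R,11R,13S,16R).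

## Route

Step 1
Reactants: 1 (S)-2-(2,2-dimethyl-1,3-dioxolan-4-yl)ethanol
Product: 2 (S)-2-(2,2-dimethyl-1,3-dioxolan-4-yl)acetaldehyde
Conditions: TEMPO (10 mol %), PhI(OAc)2, CH2Cl2, rt
Reagents that add atoms: none
Why: Oxoammonium (TEMPO) oxidation stops at the aldehyde under near-neutral conditions, so the acetal and the bought (S) centre are untouched.

Step 2
Reactants: 2 (S)-2-(2,2-dimethyl-1,3-dioxolan-4-yl)acetaldehyde
Product: 3 (S)-2-(2,2-dimethyl-1,3-dioxolan-4-yl)prop-2-enal
Conditions: 37% aq. CH2O, pyrrolidine (10 mol %), EtCO2H (10 mol %), i-PrOH, 45 °C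
Reagents that add atoms: formaldehyde, C=O
Why: Amine-catalysed Mannich condensation–elimination (α-methylenation of an aldehyde) adds C1 to the future C10 without touching the adjacent acetal stereocentre.

Step 3
Reactants: 4 4-bromofuran-2(5H)-one
Product: 5 4-ethenylfuran-2(5H)-one
Conditions: Bu3SnCH=CH2, Pd(PPh3)4 (5 mol %), toluene, 90 °C
Reagents that add atoms: tributyl(ethenyl)stannane, C=C[Sn](CCCC)(CCCC)CCCC
Why: Stille cross-coupling of the vinylogous acyl bromide gives the 2-substituted diene that carries C2–C6 and C19.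

Step 4
Reactants: 3 (S)-2-(2,2-dimethyl-1,3-dioxolan-4-yl)prop-2-enal; 5 4-ethenylfuran-2(5H)-one
Product: 7 (7R)-7-[(4S)-2,2-dimethyl-1,3-dioxolan-4-yl]-1-oxo-1,3,4,5,6,7-hexahydro-2-benzofuran-7-carbaldehyde, via primary cycloadduct 6 (not isolated)
Conditions: MgBr2·OEt2 (1.5 equiv), CH2Cl2, −20 °C to rt; then DBU (10 mol %)
Reagents that add atoms: none
Why: An ortho-selective Diels–Alder reaction builds ring A; the MgBr2 chelate between the aldehyde and the dioxolane oxygen exposes the H-face of the acetal centre, which sets quaternary C10, and DBU then conjugates the alkene to the butenolide, erasing the C5 centre of 6.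

Step 5
Reactants: 7 butenolide aldehyde
Product: 8 (7R)-7-[(1E)-buta-1,3-dien-1-yl]-7-[(4S)-2,2-dimethyl-1,3-dioxolan-4-yl]-4,5,6,7-tetrahydro-2-benzofuran-1(3H)-one
Conditions: CH2=CHCH2PBu3Br, KOC(CH3)3, THF, −78 to 0 °C
Reagents that add atoms: allyltributylphosphonium bromide, C=CC[P+](CCCC)(CCCC)CCCC.[Br-]
Why: Wittig olefination with an allylic trialkylphosphonium ylide is E-selective and converts the C9 aldehyde into the terminal diene (C9, C11–C13).

Step 6
Reactants: 8 dienyl butenolide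
Product: 10 (3aR,7R,7aR)-7-[(1E)-buta-1,3-dien-1-yl]-7-[(4S)-2,2-dimethyl-1,3-dioxolan-4-yl]-3a-methylhexahydro-2-benzofuran-1(3H)-one, via lithium enolate 9 (not isolated)
Conditions: Me2CuLi (from MeLi and CuI), Et2O, −78 to −20 °C; then NH4Cl (aq)
Reagents that add atoms: lithium dimethylcuprate, [Li+].C[Cu-]C
Why: Cuprate 1,4-addition to the butenolide makes quaternary C4, with methyl entering syn to the flat butadienyl group and anti to the bulkier dioxolanyl group on C10; protonation of the enolate gives the cis-fused γ-lactone (C5).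

Step 7
Reactants: 10 methylated dioxolanyl lactone
Product: 12 (3aR,7R,7aR)-7-[(1E)-buta-1,3-dien-1-yl]-3a-methyl-1-oxooctahydro-2-benzofuran-7-carbaldehyde, via diol 11 (not isolated)
Conditions: H5IO6, EtOAc, 0 °C to rt
Reagents that add atoms: none
Why: Periodic acid hydrolyses the terminal acetonide and cleaves the 1,2-diol (Malaprade cleavage), converting the spent control element into the C20 aldehyde.

Step 8
Reactants: 12 C20 aldehyde
Product: 13 (3aR,7R,7aR)-7-[(1E)-buta-1,3-dien-1-yl]-7-(hydroxymethyl)-3a-methylhexahydro-2-benzofuran-1(3H)-one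
Conditions: NaBH4, MeOH, −20 °C; AcOH quench
Reagents that add atoms: none
Why: Chemoselective borohydride reduction of the aldehyde leaves the lactone and diene intact, and the cold acidic quench limits lactone migration to the new alcohol.

Step 9
Reactants: 13 hydroxymethyl dienyl lactone
Product: 14 acrylate ester of 13 at the C20 oxygen
Conditions: CH2=CHCOCl, Et3N, DMAP (5 mol %), CH2Cl2, 0 °C
Reagents that add atoms: acryloyl chloride, C=CC(=O)Cl
Why: O-Acylation attaches the dienophile (C7, C8, C14) to C20.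

Step 10
Reactants: 14 triene ester
Product: 15 tricyclic bis-lactone with a C11=C12 alkene (γ-lactone ring A spiro at C10 to the cis-fused δ-lactone/cyclohexene; H-8β, H-9β)
Conditions: toluene (5 mM), BHT (cat.), 190 °C, sealed tube
Reagents that add atoms: none
Why: The key ester-tethered intramolecular Diels–Alder reaction closes ring B and ring C at once; the tether fixes the C8–C9/C13–C14 regiochemistry, the endo lactone carbonyl gives the cis fusion, and the diene reacts on the face that keeps C11 away from the crowded C5–C4 side of ring A, so C9 and C8 follow from C10.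

Step 11
Reactants: 15 tricyclic alkene
Product: 16 11β,12β-epoxide of 15
Conditions: mCPBA, NaHCO3, CH2Cl2, 0 °C
Reagents that add atoms: meta-chloroperoxybenzoic acid, O=C(OO)c1cccc(Cl)c1
Why: Prilezhaev epoxidation of the only alkene occurs from the convex β-face; the configuration is unimportant because C11 becomes a carbonyl.

Step 12
Reactants: 16 epoxide
Product: 17 11β-hydroxy-12-ene allylic alcohol
Conditions: Et2Al(tmp) (from Et2AlCl and lithium 2,2,6,6-tetramethylpiperidide), toluene, 0 °C; then H2O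
Reagents that add atoms: none
Why: Aluminium-amide epoxide-to-allylic-alcohol isomerisation (syn β-elimination) removes an accessible C13 methylene proton rather than the hindered C9 methine, leaving the oxygen on C11.

Step 13
Reactants: 17 allylic alcohol
Product: 18 11-oxo-12-ene enone
Conditions: Dess–Martin periodinane, NaHCO3, CH2Cl2, rt
Reagents that add atoms: none
Why: Dess–Martin oxidation of the allylic alcohol gives the enone under neutral conditions, so C9 is not epimerised.

Step 14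
Reactants: 18 enone
Product: 19 13β-[1-(methoxycarbonyl)ethyl] 11-(tert-butyldimethylsilyloxy)-11-ene tricycle (C16 epimers)
Conditions: CH3CH=C(OMe)OSiMe2(t-Bu), TBSOTf (10 mol %), CH2Cl2, −78 °C
Reagents that add atoms: tert-butyl[(1-methoxyprop-1-en-1-yl)oxy]dimethylsilane, CC=C(OC)O[Si](C)(C)C(C)(C)C
Why: Mukaiyama–Michael addition delivers C15–C17 to C13 on the convex β-face of the cis-fused bicycle (anti to the C7 carbonyl on C8) and traps C11 as its silyl enol ether; the C16 centre does not matter here.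

Step 15
Reactants: 19 silyl enol ether ester
Product: 20 11α-(tert-butyldimethylsilyloxy) 13β-[1-(methoxycarbonyl)ethyl] saturated tricycle (C16 epimers)
Conditions: H2 (1 atm), Pd/C (10 wt %), EtOAc, rt
Reagents that add atoms: none
Why: Heterogeneous hydrogenation of the silyl enol ether adds hydrogen from the same convex β-face, which gives the protected 11α oxygen directly.

Step 16
Reactants: 20 silyl ether ester
Product: 22 11-O-tert-butyldimethylsilyl guidongnin C, via lithium enolate 21 (not isolated)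
Conditions: LiN(SiMe3)2 (2.5 equiv), THF, −78 to −20 °C; then AcOH, −78 °C
Reagents that add atoms: none
Why: Intramolecular Claisen (Dieckmann-type) acylation of the lactone enolate by the β-side-chain ester closes ring D and makes C8 quaternary (only a β bond can bridge to C13); the product sits as its C15 enolate, and cold protonation from the open exo face (C14 side) places the C17 methyl endo (16R).

Step 17
Reactants: 22 11-O-silyl guidongnin C
Product: 23 guidongnin C
Conditions: HF·pyridine, pyridine, THF, 0 °C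
Reagents that add atoms: none
Why: Buffered fluoride desilylation frees the C11 alcohol without base, so the epimerisable C16 centre is kept.

## Compound list

1 | (S)-2-(2,2-dimethyl-1,3-dioxolan-4-yl)ethanol | OCC[C@H]1COC(C)(C)O1 | starting material
2 | (S)-2-(2,2-dimethyl-1,3-dioxolan-4-yl)acetaldehyde | O=CC[C@H]1COC(C)(C)O1 | intermediate
3 | (S)-2-(2,2-dimethyl-1,3-dioxolan-4-yl)prop-2-enal | C=C(C=O)[C@H]1COC(C)(C)O1 | intermediate
4 | 4-bromofuran-2(5H)-one | O=C1C=C(Br)CO1 | starting material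
5 | 4-ethenylfuran-2(5H)-one | C=CC1=CC(=O)OC1 | intermediate
6 | primary cycloadduct, (7R)-7-[(4S)-2,2-dimethyl-1,3-dioxolan-4-yl]-1-oxo-1,3,5,6,7,7a-hexahydro-2-benzofuran-7-carbaldehyde (C7a epimers, not isolated) | CC1(C)OC[C@@H](O1)[C@@]2(C=O)CCC=C3COC(=O)C32 | intermediate
7 | (7R)-7-[(4S)-2,2-dimethyl-1,3-dioxolan-4-yl]-1-oxo-1,3,4,5,6,7-hexahydro-2-benzofuran-7-carbaldehyde | CC1(C)OC[C@@H](O1)[C@@]2(C=O)CCCC3=C2C(=O)OC3 | intermediate
8 | (7R)-7-[(1E)-buta-1,3-dien-1-yl]-7-[(4S)-2,2-dimethyl-1,3-dioxolan-4-yl]-4,5,6,7-tetrahydro-2-benzofuran-1(3H)-one | CC1(C)OC[C@@H](O1)[C@@]2(/C=C/C=C)CCCC3=C2C(=O)OC3 | intermediate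
9 | lithium enolate of 10 (C4 methylated, C5=C6 enolate, not isolated) | [Li+].CC1(C)OC[C@@H](O1)[C@@]2(/C=C/C=C)CCC[C@@]3(C)COC([O-])=C32 | intermediate
10 | (3aR,7R,7aR)-7-[(1E)-buta-1,3-dien-1-yl]-7-[(4S)-2,2-dimethyl-1,3-dioxolan-4-yl]-3a-methylhexahydro-2-benzofuran-1(3H)-one | CC1(C)OC[C@@H](O1)[C@@]2(/C=C/C=C)CCC[C@@]3(C)COC(=O)[C@H]32 | intermediate
11 | (3aR,7R,7aR)-7-[(1E)-buta-1,3-dien-1-yl]-7-[(1S)-1,2-dihydroxyethyl]-3a-methylhexahydro-2-benzofuran-1(3H)-one (not isolated) | OC[C@@H](O)[C@@]1(/C=C/C=C)CCC[C@@]2(C)COC(=O)[C@H]21 | intermediate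
12 | (3aR,7R,7aR)-7-[(1E)-buta-1,3-dien-1-yl]-3a-methyl-1-oxooctahydro-2-benzofuran-7-carbaldehyde | O=C[C@@]1(/C=C/C=C)CCC[C@@]2(C)COC(=O)[C@H]21 | intermediate
13 | (3aR,7R,7aR)-7-[(1E)-buta-1,3-dien-1-yl]-7-(hydroxymethyl)-3a-methylhexahydro-2-benzofuran-1(3H)-one | OC[C@@]1(/C=C/C=C)CCC[C@@]2(C)COC(=O)[C@H]21 | intermediate
14 | [(3aR,7R,7aR)-7-[(1E)-buta-1,3-dien-1-yl]-3a-methyl-1-oxooctahydro-2-benzofuran-7-yl]methyl prop-2-enoate | C=CC(=O)OC[C@@]1(/C=C/C=C)CCC[C@@]2(C)COC(=O)[C@H]21 | intermediate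
15 | tricyclic bis-lactone, C11=C12 alkene, H-8β, H-9β (6,19-γ-lactone ring A spiro at C10 to cis-fused 7,20-δ-lactone/cyclohexene) | C1=C[C@H]2[C@@]3(CCC[C@@]4(C)COC(=O)[C@H]43)COC(=O)[C@H]2CC1 | intermediate
16 | 11β,12β-epoxide of 15 | C1C[C@@H]2C(=O)OC[C@]3(CCC[C@@]4(C)COC(=O)[C@H]43)[C@@H]2[C@H]4O[C@@H]14 | intermediate
17 | 11β-hydroxy-12-ene tricyclic bis-lactone | O[C@H]1C=CC[C@@H]2C(=O)OC[C@]3(CCC[C@@]4(C)COC(=O)[C@H]43)[C@H]12 | intermediate
18 | 11-oxo-12-ene tricyclic bis-lactone (enone) | O=C1C=CC[C@@H]2C(=O)OC[C@]3(CCC[C@@]4(C)COC(=O)[C@H]43)[C@H]12 | intermediate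
19 | 13β-[1-(methoxycarbonyl)ethyl]-11-(tert-butyldimethylsilyloxy)-11-ene tricyclic bis-lactone (C16 epimers) | COC(=O)C(C)[C@@H]1C=C(O[Si](C)(C)C(C)(C)C)[C@H]2[C@@]3(CCC[C@@]4(C)COC(=O)[C@H]43)COC(=O)[C@H]2C1 | intermediate
20 | 13β-[1-(methoxycarbonyl)ethyl]-11α-(tert-butyldimethylsilyloxy) tricyclic bis-lactone (C16 epimers) | COC(=O)C(C)[C@@H]1C[C@@H](O[Si](C)(C)C(C)(C)C)[C@H]2[C@@]3(CCC[C@@]4(C)COC(=O)[C@H]43)COC(=O)[C@H]2C1 | intermediate
21 | lithium C15 enolate of 22 (not isolated) | [Li+].CC1=C([O-])[C@]23C[C@H]1C[C@@H](O[Si](C)(C)C(C)(C)C)[C@H]2[C@@]1(CCC[C@@]2(C)COC(=O)[C@H]21)COC3=O | intermediate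
22 | 11-O-tert-butyldimethylsilyl guidongnin C | C[C@H]1C(=O)[C@]23C[C@H]1C[C@@H](O[Si](C)(C)C(C)(C)C)[C@H]2[C@@]1(CCC[C@@]2(C)COC(=O)[C@H]21)COC3=O | intermediate
23 | guidongnin C (4R,5R,8S,9S,10R,11R,13S,16R) | C[C@H]1C(=O)[C@]23C[C@H]1C[C@@H](O)[C@H]2[C@@]1(CCC[C@@]2(C)COC(=O)[C@H]21)COC3=O | target

## Step count and risks

Total: 17 steps. Longest linear sequence: 16 steps (1 to 23 through steps 1, 2 and 4–17); step 3 makes the diene partner separately.

Most likely to fail:

Step 4 (ring A Diels–Alder). Diene 5 is electron-poor and the enal is hindered, so the rate and the chelation-controlled facial selectivity are both uncertain. Fallback, setting out from 5: reduce it with i-Bu2AlH to the lactol 4-ethenyl-2,5-dihydrofuran-2-ol F1 and silylate this to tert-butyl[(4-ethenyl-2,5-dihydrofuran-2-yl)oxy]dimethylsilane F2, a diene without the deactivating carbonyl. Its MgBr2-mediated cycloaddition with 3 gives the silyl acetal cycloadduct F3, Bu4NF/AcOH frees the lactol cycloadduct F4, and TEMPO/PhI(OAc)2 oxidation to 6 followed by DBU rejoins the route at 7.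

Step 6 (cuprate methylation). The β-carbon is fully substituted, and the facial preference rests on the butadienyl group being smaller than the dioxolanyl group. Fallback, setting out from 7: reduce the aldehyde (NaBH4, CeCl3, −40 °C) to the hydroxymethyl butenolide F5, whose lithium alkoxide is both the small C10 substituent and a directing group for Me2CuLi, giving the methylated hydroxy lactone F6. Dess–Martin oxidation gives the methylated lactone aldehyde F7, and the olefination of step 5 rejoins the route at 10.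

Step 16 (Claisen closure and C16 protonation). The bridging acylation may be sluggish, and protonation of enolate 21 may give the 16-epimer. Fallback, setting out from 18: Mukaiyama–Michael addition of tert-butyl[(1-methoxyethenyl)oxy]dimethylsilane gives the acetate adduct F8 and hydrogenation gives the saturated silyl ether ester F9. The same LiN(SiMe3)2 closure gives the C16-unsubstituted bridged ketone F10, α-methylenation ((CH2O)n, PhNHMe·CF3CO2H, THF, reflux) gives the 16-methylene ketone F11, and hydrogenation over Pd/C from the exo face sets C16 and rejoins the route at 22.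

Further compounds
F1 | step 4 | 4-ethenyl-2,5-dihydrofuran-2-ol | OC1OCC(C=C)=C1
F2 | step 4 | tert-butyl[(4-ethenyl-2,5-dihydrofuran-2-yl)oxy]dimethylsilane | CC(C)(C)[Si](C)(C)OC1OCC(C=C)=C1
F3 | step 4 | silyl acetal cycloadduct, (7R)-1-(tert-butyldimethylsilyloxy)-7-[(4S)-2,2-dimethyl-1,3-dioxolan-4-yl]-1,3,5,6,7,7a-hexahydro-2-benzofuran-7-carbaldehyde | CC1(C)OC[C@@H](O1)[C@@]2(C=O)CCC=C3COC(O[Si](C)(C)C(C)(C)C)C32
F4 | step 4 | lactol cycloadduct, (7R)-7-[(4S)-2,2-dimethyl-1,3-dioxolan-4-yl]-1-hydroxy-1,3,5,6,7,7a-hexahydro-2-benzofuran-7-carbaldehyde | CC1(C)OC[C@@H](O1)[C@@]2(C=O)CCC=C3COC(O)C32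
F5 | step 6 | (7S)-7-[(4S)-2,2-dimethyl-1,3-dioxolan-4-yl]-7-(hydroxymethyl)-4,5,6,7-tetrahydro-2-benzofuran-1(3H)-one | CC1(C)OC[C@@H](O1)[C@@]2(CO)CCCC3=C2C(=O)OC3
F6 | step 6 | (3aR,7S,7aR)-7-[(4S)-2,2-dimethyl-1,3-dioxolan-4-yl]-7-(hydroxymethyl)-3a-methylhexahydro-2-benzofuran-1(3H)-one | CC1(C)OC[C@@H](O1)[C@@]2(CO)CCC[C@@]3(C)COC(=O)[C@H]32
F7 | step 6 | (3aR,7R,7aR)-7-[(4S)-2,2-dimethyl-1,3-dioxolan-4-yl]-3a-methyl-1-oxooctahydro-2-benzofuran-7-carbaldehyde | CC1(C)OC[C@@H](O1)[C@@]2(C=O)CCC[C@@]3(C)COC(=O)[C@H]32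
F8 | step 16 | 13β-(methoxycarbonylmethyl)-11-(tert-butyldimethylsilyloxy)-11-ene tricyclic bis-lactone | COC(=O)C[C@@H]1C=C(O[Si](C)(C)C(C)(C)C)[C@H]2[C@@]3(CCC[C@@]4(C)COC(=O)[C@H]43)COC(=O)[C@H]2C1
F9 | step 16 | 13β-(methoxycarbonylmethyl)-11α-(tert-butyldimethylsilyloxy) tricyclic bis-lactone | COC(=O)C[C@@H]1C[C@@H](O[Si](C)(C)C(C)(C)C)[C@H]2[C@@]3(CCC[C@@]4(C)COC(=O)[C@H]43)COC(=O)[C@H]2C1
F10 | step 16 | 17-nor analogue of 22 (C16 methylene ketone without the methyl group) | C1C(=O)[C@]23C[C@H]1C[C@@H](O[Si](C)(C)C(C)(C)C)[C@H]2[C@@]1(CCC[C@@]2(C)COC(=O)[C@H]21)COC3=O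
F11 | step 16 | 16,17-didehydro analogue of 22 (exocyclic enone) | C=C1C(=O)[C@]23C[C@H]1C[C@@H](O[Si](C)(C)C(C)(C)C)[C@H]2[C@@]1(CCC[C@@]2(C)COC(=O)[C@H]21)COC3=O
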